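A neighbour flask charged with twice the catalyst is the plain test of this one: does the rate of making product follow the catalyst?

    substrate + coupling partner + catalyst → product + catalyst, rate k1*[substrate]*[coupling partner]*[catalyst]/(1 + ([substrate]/sat1)) (sat1 = 0.074 M, k1 = 3.8 × 10⁶ M⁻² h⁻¹)
    coupling partner + catalyst ⇌ idle complex, settled at all times (K2 = 79 M⁻¹)
    gas ⇌ coupling partner, rate k3*(csat - [coupling partner]) (k3 = 0.14 h⁻¹, csat = 5.9 mM)

substrate 40 mM; gas 5.9 mM (held); catalyst 40 µM

- apparent order in catalyst when 30% of the substrate are converted (percent change of the rate of making product for one percent more catalyst charged)

The first step is first order in the coupling partner, so it removes dissolved partner pseudo-first-order. The coefficient of that loss, the rate constant times substrate times catalyst divided by the substrate term of the rate law, is here called the draw. With 70.0% of the substrate charge left, the draw is 3.09 h⁻¹.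

But the second step takes catalyst away according to the dissolved partner, so that level comes next. The third step refills the partner in proportion to its gap from csat, and balance puts the partner at the fraction transfer/(transfer + draw) of csat. The draw is 22.1 times the transfer coefficient, so gas transfer is the rate-limiting step. At that level the idle complex holds 1.98% of the catalyst charge, so the draw stands uncorrected.

The flask starts with no partner dissolved, but the level relaxes within 0.310 h, far less than the 14.5 h the gas needs at its highest rate for this conversion.

The rate goes as draw/(transfer + draw), so the order in catalyst, the logarithmic slope of that fraction in the draw, is its complement transfer/(transfer + draw): 0.0434.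

The forecast gives 0.045, a little above this reckoning, holding that “the reaction is almost entirely mass-transfer limited”.

The simulated flask gives 0.050. Its percent change of rate for one percent more on the rate constant of the first step reads 0.051. In the neighbour flask the draw doubles to 6.18 h⁻¹, so draw/(transfer + draw) predicts a rate factor of 1.02. The run with twice the catalyst gives 1.03.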